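## The problem

7-O-Methyltetrahydroochnaflavone (21) consists of two flavanones joined by a diaryl ether: the oxygen on C3' of ring B of unit 1 (the 5-hydroxy-7-methoxyflavanone) is bonded to C4' of ring B of unit 2 (the 5,7-dihydroxyflavanone). The halves differ only in the methyl ether at C7 of unit 1 and in the substitution of their rings B. The ether core must therefore carry two distinguishable one-carbon handles, and the halves must stay distinguishable until each ring A is attached. The only stereocentres are C2 of unit 1 and C2 of unit 2, both (S). They are separated by two benzene rings and an oxygen, so neither can direct the other and each must be set by an external chiral agent. Isomers that differ at one of these remote centres will be hard to separate, so selectivity per site must be high. A 5-hydroxyflavanone opens to its 2'-hydroxychalcone under base (retro-oxa-Michael), and the free 4'-hydroxyl para to C2 in unit 1 makes this easier, so both centres racemise readily in base and on prolonged heating in acid. The stereocentres should therefore be made late, on fully protected material, and the last deprotection must be neutral. The feature that opens an unusual route is ring B of unit 2: it bears only an oxygen at C4' and a carbon substituent at C1', with four unsubstituted CH positions. A 2-pyrone with an acyl group at C5 delivers exactly this 1,4-pattern when it cycloadds to an alkynyl ether and expels CO2.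

## Retrosynthesis

**21 from 20.** No skeletal bond is cut. The four free phenols of 21 are traced back to the four benzyl ethers of 20, and the methyl ether at C7 of unit 1 is untouched. Benzyl is chosen over methyl or silyl because hydrogenolysis is neutral; Lewis-acid demethylation or fluoride would endanger the two C2 centres. The forward step must cleave four O–benzyl bonds without opening the benzylic C2–O1 bonds.

**20 from 19 and 18.** The C2–H and C3–H bonds of both rings C are removed, which leads to the achiral biflavone 18. The neighbouring disconnection, O1–C2 of a bis-chalcone, would set C2 by an oxa-Michael addition that is reversible and poorly controlled for chalcones of this type. The flat, robust biflavone instead lets every C–C and C–O bond be made with strong base, acid and heat before any stereocentre exists. The forward reaction must deliver hydrogen to the same face of two independent C2=C3 bonds under catalyst control. Over-reduction of the ketones to the bis(flavan-4-ol) 19 is accepted and corrected by oxidation to 20.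

**18 from 17, and 17 from 14 and 16.** Ring C of unit 1 is opened at O1–C2 and then at C2–C3, which gives the chalcone 17 and from it the aldehyde 14 and the acetophenone 16. The aldehyde is the oxidation level the ring B carbon already has in the starting material, so no redox adjustment is needed. The alternative acylation route would cost an oxidation and an acyl transfer. The forward steps are an aldol condensation and an oxidative ring closure.

**14 from 13, and 13 from 10 and 12.** Ring C of unit 2 is opened at O1–C2 and C2–C3, which gives the diketone 13 and from it the methyl ester 10 and the acetophenone 12. The ester carbon of 10 becomes C2 of unit 2. Unit 2 is built first because the ester needs a strong amide base that a free aldehyde would not survive, whereas the acetal on the other ring is inert to base. The same acid that closes the pyranone then releases the aldehyde, so the two handles differentiate themselves without extra steps.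

**10 from 7 and 8.** The bonds C3'–C4' and C5'–C6' of ring B of unit 2 are cut. This takes the ring apart into methyl coumalate 8 (C1', C2', C3', C6' and the ester carbon) and the two alkyne carbons of the ynol ether 7 (C4', C5'). The neighbouring cut is the aryl–oxygen bond, served by substitution on a 4-halobenzoate. It is shorter and is kept as the fallback. The pyrone route offers in exchange a neutral, metal-free ring synthesis whose regiochemistry follows from the polarisation of both partners, and it makes ring B of unit 2 variable through the pyrone. The ether oxygen is never attached to that ring by substitution because it arrives as the oxygen of the alkyne. The precursors are a purchased pyrone and a phenol-derived alkyne. The forward reaction must give para orientation and must be faster than decomposition of 7.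

**7 from 4, 4 from 2 and 3, 2 from 1.** The O–C≡C unit is traced to trichloroethylene 3, which transfers a dichlorovinyl group to the phenol 2. Two equivalents of n-BuLi then convert the dichlorovinyl ether 4 into the alkyne. The aldehyde of 1 is masked as a dioxolane first, so that acid never meets the dichlorovinyl ether and n-BuLi never meets a carbonyl group.

**12 from 11, 16 from 15.** The two ring A building blocks come from phloroacetophenone 11 and from purchased 2',6'-dihydroxy-4'-methoxyacetophenone 15 by benzylation. The hydroxyl hydrogen-bonded to the acetyl group stays free, and it is the one needed for ring closure. Buying 15 settles the methoxy/hydroxy distinction between the two rings A at no cost in steps.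

## Roads not taken

**Alternative 1:** Both rings C would be closed at C2–C3. The bis(diazoketone) A1 has a diazoacetyl group on each ring A next to a benzylic aryl ether. With Rh2(PTTL)4 (dirhodium tetrakis[N-phthaloyl-tert-leucinate]) of the handedness appropriate to the (2S) series, it would lose two molecules of dinitrogen, and each carbene would insert into the adjacent O–CH2 bond to give the bis-silyl dibenzyl bis-flavanone A2.
- Merits: both rings and both stereocentres form in one neutral catalytic step, and the ketones appear at the correct oxidation level. Nothing like the reduction–reoxidation of steps 11 and 12 is needed. The diaryl ether core of A1 could even be drawn from 10.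
- Weak points: the carbene sits five atoms from the ether oxygen. Attack of that oxygen to form a five-membered oxonium ylide, followed by a [1,2]-shift of the benzyl group, is the classical competitor of six-membered C–H insertion in such substrates, and it is intrinsic to the substrate. Carbenes that carry only an acceptor group usually insert with moderate enantioselectivity, and two sites must each be highly selective. The diazoketones must also be made from hindered 2,6-dioxygenated benzoic acids.
- Comparison: this road is shorter after the ether core and better in redox economy. The chosen plan relies instead on a stereo-setting reaction type already demonstrated on flavones, and on ring closures with no chemoselectivity question.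

**Alternative 2:** Ring A of unit 1 would be made last, by cutting C5–C6, C7–C8 and C4a–C5. The enantiopure 2-aryl-dihydropyranone A3 carries a diazoacetyl group on the carbon that becomes C8a and already contains the finished unit 2. Under blue light it would undergo Wolff rearrangement to a vinylketene, which on warming with methoxyacetylene A4 would give the dibenzyl ether A5 by [2+2] addition, four-electron ring opening and six-electron ring closure.
- Merits: the 5-hydroxy-7-methoxy pattern is created directly in its final form, with regiochemistry fixed by the alkyne. C2 of unit 1 could be set early by an asymmetric hetero-Diels–Alder reaction, which is more reliable than a late facial selection on a flavone.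
- Weak points: C2 is β to the ketone through O1, so A3 and A5 can open by retro-oxa-Michael during the thermal cascade, more so once the 5-hydroxyl is free. Unit 2, with its own labile centre, must survive photolysis and heating. A4 is volatile and unstable. Only one of the two rings A is addressed, so unit 2 needs a second, separate asymmetric synthesis and the route is linear.
- Comparison: this road is better in protecting-group economy for unit 1 and possibly in stereocontrol at C2 of unit 1. The chosen plan makes both centres at the very end on robust material, and its methoxy/hydroxy distinction is bought with 15.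

**Alternative 3:** Both rings C would be closed at O1–C8a. The dibromo tetraol A6 has two 1,3-diol chains, each next to an aryl bromide. With Pd(OAc)2, a bulky biaryl di-tert-butylphosphine and Cs2CO3 it would cyclise twice to the bis(flavan-4-ol) A7. Only the C2 hydroxyl can reach C8a through a six-membered ring, since the C4 hydroxyl would have to form a four-membered one.
- Merits: the C2–O bond is never broken, so the configuration set at the carbinol stage by ordinary asymmetric carbonyl chemistry is carried through with retention, and it can be purified before the rings close. This is more secure than any facial selection on a flavone. A7 is the same compound as 19, so from there the two plans coincide.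
- Weak points: A6 has four stereocentres, two of which are discarded by the later oxidation. Building two enantiopure 1,3-diols on the ether core with two different bromoaryl partners takes considerably more steps than steps 5 to 11. Palladium alkoxides of secondary benzylic alcohols tend to undergo β-hydride elimination, which gives a ketone and the reduced arene. The electron-rich aryl bromides add slowly to palladium.
- Comparison: this road is better in stereochemical security. The chosen plan reaches the same intermediate 19 in fewer steps from cheaper materials, and it keeps a kinetic resolution in reserve if the catalyst falls short.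

Key step: step 4

Assumption: the (R,R) carbene ligand of step 11 is taken to deliver hydrogen to the face that gives the (2S) series; if a simple model flavone shows the opposite sense, the (S,S) ligand is used instead.

## Route

Step 1
Reactants: 1 4-(benzyloxy)-3-hydroxybenzaldehyde
Product: 2 2-(benzyloxy)-5-(1,3-dioxolan-2-yl)phenol
Conditions: ethylene glycol (5 equiv), p-TsOH·H2O (cat.), toluene, reflux, Dean–Stark
Reagents that add atoms: ethylene glycol, OCCO
Why: Acid-catalysed acetalisation with azeotropic removal of water; the aldehyde must be masked before n-BuLi is used in step 3, and the dioxolane is stable to every basic step up to step 6.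

Step 2
Reactants: 2 2-(benzyloxy)-5-(1,3-dioxolan-2-yl)phenol; 3 trichloroethylene
Product: 4 2-[4-(benzyloxy)-3-{[(E)-1,2-dichloroethenyl]oxy}phenyl]-1,3-dioxolane
Conditions: 3 (1.5 equiv), K2CO3 (2 equiv), DMF, 70 °C
Reagents that add atoms: none
Why: O-Dichlorovinylation of a phenoxide with trichloroethylene, a known route to aryl 1,2-dichlorovinyl ethers: base forms dichloroacetylene in the flask, the phenoxide adds to it and anti protonation gives the (E) ether; the acetal is inert to carbonate.

Step 3
Reactants: 4 2-[4-(benzyloxy)-3-{[(E)-1,2-dichloroethenyl]oxy}phenyl]-1,3-dioxolane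
Product: 7 2-[4-(benzyloxy)-3-(ethynyloxy)phenyl]-1,3-dioxolane, via chloroethynyl ether 5 (not isolated), via lithium aryloxyacetylide 6 (not isolated)
Conditions: n-BuLi (2.5 equiv), THF, −78 → −40 °C; MeOH, −78 °C; cold neutral aqueous work-up, toluene solution kept at or below 0 °C and used at once
Reagents that add atoms: none
Why: Ynol ether synthesis from a 1,2-dichlorovinyl ether: deprotonation and loss of LiCl give the chloroalkyne 5, chlorine–lithium exchange gives the acetylide 6, and protonation at low temperature gives 7; the aryl benzyl ether and the acetal tolerate n-BuLi at −78 °C.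

Step 4
Reactants: 7 2-[4-(benzyloxy)-3-(ethynyloxy)phenyl]-1,3-dioxolane; 8 methyl coumalate (methyl 2-oxo-2H-pyran-5-carboxylate)
Product: 10 methyl 4-[2-(benzyloxy)-5-(1,3-dioxolan-2-yl)phenoxy]benzoate, via bridged bicyclic lactone 9 (not isolated)
Conditions: 8 (2 equiv), toluene, 80 °C, cold solution of 7 added over 4 h; then 100 °C
Reagents that add atoms: none
Why: Inverse-demand Diels–Alder reaction of the 2-pyrone 8 (diene C3 to C6, made electron-poor by the lactone and the C5 ester) with the electron-rich alkyne 7, followed by cycloreversion of the bridged lactone 9 with loss of CO2. The closest known reaction type is the cycloaddition–decarboxylation of coumalate esters with ynamines, ketene acetals, enol ethers and alkynes, which gives para-substituted benzoates; an aryloxyalkyne is a new partner within this class. Ring B of unit 2 closes by a concerted, asynchronous [4+2] cycloaddition that forms C5'–C6' (terminal alkyne carbon to pyrone C6) and C3'–C4' (oxygen-bearing alkyne carbon to pyrone C3). Because the dienophile is an alkyne, loss of CO2 from 9 leaves the ring aromatic without an oxidant. No stereocentre is created: the two bridgehead carbons of 9 are transient and end as sp2 carbons of 10. The selectivity needed is para against meta; the terminal carbon of 7 is its most nucleophilic atom and C6 of 8, conjugated to both carbonyl groups, is its most electrophilic, and the unhindered CH terminus reinforces this orientation. Benzyl ether, dioxolane and ester are inert to neutral heating, and slow addition of 7 to excess 8 keeps its concentration low so that cycloaddition outruns its self-reaction.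

Step 5
Reactants: 11 1-(2,4,6-trihydroxyphenyl)ethanone
Product: 12 1-[2,4-bis(benzyloxy)-6-hydroxyphenyl]ethanone
Conditions: BnBr (2.1 equiv), K2CO3 (2.2 equiv), DMF, rt → 60 °C
Reagents that add atoms: benzyl bromide, BrCc1ccccc1
Why: Williamson etherification; the hydroxyl hydrogen-bonded to the acetyl carbonyl is the least reactive, so two equivalents of benzyl bromide stop at the 4,6-dibenzyl ether, the usual selective protection of phloroacetophenone.

Step 6
Reactants: 10 methyl 4-[2-(benzyloxy)-5-(1,3-dioxolan-2-yl)phenoxy]benzoate; 12 1-[2,4-bis(benzyloxy)-6-hydroxyphenyl]ethanone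
Product: 13 1-[2,4-bis(benzyloxy)-6-hydroxyphenyl]-3-{4-[2-(benzyloxy)-5-(1,3-dioxolan-2-yl)phenoxy]phenyl}propane-1,3-dione
Conditions: 12 (1.1 equiv), LiN(SiMe3)2 (3.5 equiv), THF, −78 → −10 °C; then 10, −10 °C → 40 °C; AcOH quench at 0 °C
Reagents that add atoms: none
Why: Crossed Claisen condensation of the phenoxide–enolate dianion of 12 with the non-enolisable methyl ester, the direct-ester variant of the Baker–Venkataraman route to 1-(2-hydroxyaryl)-1,3-diketones; the diketone enolate is the thermodynamic sink and the acetal is stable to the base.

Step 7
Reactants: 13 1-[2,4-bis(benzyloxy)-6-hydroxyphenyl]-3-{4-[2-(benzyloxy)-5-(1,3-dioxolan-2-yl)phenoxy]phenyl}propane-1,3-dione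
Product: 14 4-(benzyloxy)-3-{4-[5,7-bis(benzyloxy)-4-oxo-4H-chromen-2-yl]phenoxy}benzaldehyde
Conditions: p-TsOH·H2O (20 mol%), AcOH/H2O, 70 °C
Reagents that add atoms: water, O
Why: Acid-catalysed cyclodehydration of the 1-(2-hydroxyaryl)-1,3-diketone to the flavone (the phenol adds to the distal carbonyl, then water is lost), with hydrolysis of the dioxolane in the same aqueous acid; aryl benzyl ethers withstand dilute sulfonic acid in acetic acid at this temperature.

Step 8
Reactants: 15 1-(2,6-dihydroxy-4-methoxyphenyl)ethanone
Product: 16 1-[2-(benzyloxy)-6-hydroxy-4-methoxyphenyl]ethanone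
Conditions: BnBr (1.05 equiv), K2CO3 (1.2 equiv), acetone, reflux
Reagents that add atoms: benzyl bromide, BrCc1ccccc1
Why: Williamson mono-benzylation; after the first alkylation the remaining hydroxyl is held in the hydrogen bond to the acetyl carbonyl and reacts much more slowly, the usual basis for mono-protection of 2,6-dihydroxyacetophenones.

Step 9
Reactants: 14 4-(benzyloxy)-3-{4-[5,7-bis(benzyloxy)-4-oxo-4H-chromen-2-yl]phenoxy}benzaldehyde; 16 1-[2-(benzyloxy)-6-hydroxy-4-methoxyphenyl]ethanone
Product: 17 (E)-1-[2-(benzyloxy)-6-hydroxy-4-methoxyphenyl]-3-[4-(benzyloxy)-3-{4-[5,7-bis(benzyloxy)-4-oxo-4H-chromen-2-yl]phenoxy}phenyl]prop-2-en-1-one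
Conditions: KOH (50% aq., 10 equiv), EtOH/THF, rt
Reagents that add atoms: none
Why: Claisen–Schmidt condensation (aldol addition, then E1cB dehydration) gives the (E)-2'-hydroxychalcone; the aldehyde 14 has no enolisable position and the 5,7-dialkoxyflavone ring tolerates hydroxide at room temperature.

Step 10
Reactants: 17 (E)-1-[2-(benzyloxy)-6-hydroxy-4-methoxyphenyl]-3-[4-(benzyloxy)-3-{4-[5,7-bis(benzyloxy)-4-oxo-4H-chromen-2-yl]phenoxy}phenyl]prop-2-en-1-one
Product: 18 5-(benzyloxy)-2-[4-(benzyloxy)-3-{4-[5,7-bis(benzyloxy)-4-oxo-4H-chromen-2-yl]phenoxy}phenyl]-7-methoxy-4H-chromen-4-one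
Conditions: I2 (10 mol%), DMSO, 120 °C
Reagents that add atoms: none
Why: Iodine-catalysed oxidative cyclisation of a 2'-hydroxychalcone in DMSO (oxa-Michael ring closure, α-iodination, loss of hydrogen iodide, reoxidation of iodide by DMSO), the standard chalcone-to-flavone method.

Step 11
Reactants: 18 5-(benzyloxy)-2-[4-(benzyloxy)-3-{4-[5,7-bis(benzyloxy)-4-oxo-4H-chromen-2-yl]phenoxy}phenyl]-7-methoxy-4H-chromen-4-one
Product: 19 (2S,4S)-5-(benzyloxy)-2-[4-(benzyloxy)-3-{4-[(2S,4S)-5,7-bis(benzyloxy)-4-hydroxychroman-2-yl]phenoxy}phenyl]-7-methoxychroman-4-ol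
Conditions: Ru(cod)(2-methylallyl)2 (10 mol%), 1,3-bis[(R)-1-(1-naphthyl)ethyl]imidazolinium tetrafluoroborate [(R,R)-SINpEt·HBF4] (20 mol%), KOtBu (30 mol%), catalyst preformed in hexane at 70 °C; H2 (100 bar), toluene, 25–40 °C
Reagents that add atoms: none
Why: Asymmetric hydrogenation of flavones with a chiral ruthenium N-heterocyclic carbene catalyst, a known reaction of flavones and chromones: hydrogen is delivered to one face of each C2=C3 bond under catalyst control, which sets both C2 centres as (S); the two pyranone rings are too far apart to influence each other and are reduced independently, and the accompanying ketone reduction (expected cis to the aryl group) does not matter because step 12 erases C4.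

Step 12
Reactants: 19 (2S,4S)-5-(benzyloxy)-2-[4-(benzyloxy)-3-{4-[(2S,4S)-5,7-bis(benzyloxy)-4-hydroxychroman-2-yl]phenoxy}phenyl]-7-methoxychroman-4-ol
Product: 20 (2S)-5-(benzyloxy)-2-[4-(benzyloxy)-3-{4-[(2S)-5,7-bis(benzyloxy)-4-oxochroman-2-yl]phenoxy}phenyl]-7-methoxychroman-4-one
Conditions: Dess–Martin periodinane (3 equiv), CH2Cl2, rt
Reagents that add atoms: none
Why: Dess–Martin oxidation of the two benzylic secondary alcohols to the ketones under conditions that cannot epimerise C2; any ring that escaped over-reduction in step 11 passes through unchanged, so the material converges on 20.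

Step 13
Reactants: 20 (2S)-5-(benzyloxy)-2-[4-(benzyloxy)-3-{4-[(2S)-5,7-bis(benzyloxy)-4-oxochroman-2-yl]phenoxy}phenyl]-7-methoxychroman-4-one
Product: 21 7-O-methyltetrahydroochnaflavone, (2S)-2-[3-{4-[(2S)-5,7-dihydroxy-4-oxochroman-2-yl]phenoxy}-4-hydroxyphenyl]-5-hydroxy-7-methoxychroman-4-one
Conditions: H2 (1 atm), Pd/C (10 wt%), EtOAc/MeOH, rt
Reagents that add atoms: none
Why: Hydrogenolysis of the four aryl benzyl ethers over palladium on carbon under neutral conditions; no base is present, so the 5-hydroxyflavanone rings cannot open to chalcones and both (S) centres are kept.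

## Compound list

1 | 4-(benzyloxy)-3-hydroxybenzaldehyde | O=Cc1ccc(OCc2ccccc2)c(O)c1 | starting material
2 | 2-(benzyloxy)-5-(1,3-dioxolan-2-yl)phenol | Oc1cc(C2OCCO2)ccc1OCc1ccccc1 | intermediate
3 | trichloroethylene | ClC=C(Cl)Cl | starting material
4 | 2-[4-(benzyloxy)-3-{[(E)-1,2-dichloroethenyl]oxy}phenyl]-1,3-dioxolane | Cl/C=C(/Cl)Oc1cc(C2OCCO2)ccc1OCc1ccccc1 | intermediate
5 | 2-{4-(benzyloxy)-3-[(chloroethynyl)oxy]phenyl}-1,3-dioxolane (formed in the flask in step 3) | ClC#COc1cc(C2OCCO2)ccc1OCc1ccccc1 | intermediate
6 | lithium {[2-(benzyloxy)-5-(1,3-dioxolan-2-yl)phenoxy]ethynide} (formed in the flask in step 3) | [Li]C#COc1cc(C2OCCO2)ccc1OCc1ccccc1 | intermediate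
7 | 2-[4-(benzyloxy)-3-(ethynyloxy)phenyl]-1,3-dioxolane | C#COc1cc(C2OCCO2)ccc1OCc1ccccc1 | intermediate
8 | methyl coumalate (methyl 2-oxo-2H-pyran-5-carboxylate) | COC(=O)C1=COC(=O)C=C1 | starting material
9 | methyl 5-[2-(benzyloxy)-5-(1,3-dioxolan-2-yl)phenoxy]-3-oxo-2-oxabicyclo[2.2.2]octa-5,7-diene-7-carboxylate, racemic (formed in the flask in step 4) | COC(=O)C1=CC2C(=O)OC1C=C2Oc1cc(C3OCCO3)ccc1OCc1ccccc1 | intermediate
10 | methyl 4-[2-(benzyloxy)-5-(1,3-dioxolan-2-yl)phenoxy]benzoate | COC(=O)c1ccc(Oc2cc(C3OCCO3)ccc2OCc2ccccc2)cc1 | intermediate
11 | 1-(2,4,6-trihydroxyphenyl)ethanone | CC(=O)c1c(O)cc(O)cc1O | starting material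
12 | 1-[2,4-bis(benzyloxy)-6-hydroxyphenyl]ethanone | CC(=O)c1c(O)cc(OCc2ccccc2)cc1OCc1ccccc1 | intermediate
13 | 1-[2,4-bis(benzyloxy)-6-hydroxyphenyl]-3-{4-[2-(benzyloxy)-5-(1,3-dioxolan-2-yl)phenoxy]phenyl}propane-1,3-dione | O=C(CC(=O)c1c(O)cc(OCc2ccccc2)cc1OCc1ccccc1)c1ccc(Oc2cc(C3OCCO3)ccc2OCc2ccccc2)cc1 | intermediate
14 | 4-(benzyloxy)-3-{4-[5,7-bis(benzyloxy)-4-oxo-4H-chromen-2-yl]phenoxy}benzaldehyde | O=Cc1ccc(OCc2ccccc2)c(Oc2ccc(-c3cc(=O)c4c(OCc5ccccc5)cc(OCc5ccccc5)cc4o3)cc2)c1 | intermediate
15 | 1-(2,6-dihydroxy-4-methoxyphenyl)ethanone | CC(=O)c1c(O)cc(OC)cc1O | starting material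
16 | 1-[2-(benzyloxy)-6-hydroxy-4-methoxyphenyl]ethanone | CC(=O)c1c(O)cc(OC)cc1OCc1ccccc1 | intermediate
17 | (E)-1-[2-(benzyloxy)-6-hydroxy-4-methoxyphenyl]-3-[4-(benzyloxy)-3-{4-[5,7-bis(benzyloxy)-4-oxo-4H-chromen-2-yl]phenoxy}phenyl]prop-2-en-1-one | COc1cc(O)c(C(=O)/C=C/c2ccc(OCc3ccccc3)c(Oc3ccc(-c4cc(=O)c5c(OCc6ccccc6)cc(OCc6ccccc6)cc5o4)cc3)c2)c(OCc2ccccc2)c1 | intermediate
18 | 5-(benzyloxy)-2-[4-(benzyloxy)-3-{4-[5,7-bis(benzyloxy)-4-oxo-4H-chromen-2-yl]phenoxy}phenyl]-7-methoxy-4H-chromen-4-one | COc1cc(OCc2ccccc2)c2c(c1)oc(-c1ccc(OCc3ccccc3)c(Oc3ccc(-c4cc(=O)c5c(OCc6ccccc6)cc(OCc6ccccc6)cc5o4)cc3)c1)cc2=O | intermediate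
19 | (2S,4S)-5-(benzyloxy)-2-[4-(benzyloxy)-3-{4-[(2S,4S)-5,7-bis(benzyloxy)-4-hydroxychroman-2-yl]phenoxy}phenyl]-7-methoxychroman-4-ol | COc1cc(OCc2ccccc2)c2c(c1)O[C@H](c1ccc(OCc3ccccc3)c(Oc3ccc([C@@H]4C[C@H](O)c5c(OCc6ccccc6)cc(OCc6ccccc6)cc5O4)cc3)c1)C[C@@H]2O | intermediate
20 | (2S)-5-(benzyloxy)-2-[4-(benzyloxy)-3-{4-[(2S)-5,7-bis(benzyloxy)-4-oxochroman-2-yl]phenoxy}phenyl]-7-methoxychroman-4-one | COc1cc(OCc2ccccc2)c2c(c1)O[C@H](c1ccc(OCc3ccccc3)c(Oc3ccc([C@@H]4CC(=O)c5c(OCc6ccccc6)cc(OCc6ccccc6)cc5O4)cc3)c1)CC2=O | intermediate
21 | 7-O-methyltetrahydroochnaflavone, (2S)-2-[3-{4-[(2S)-5,7-dihydroxy-4-oxochroman-2-yl]phenoxy}-4-hydroxyphenyl]-5-hydroxy-7-methoxychroman-4-one | COc1cc(O)c2c(c1)O[C@H](c1ccc(O)c(Oc3ccc([C@@H]4CC(=O)c5c(O)cc(O)cc5O4)cc3)c1)CC2=O | target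

## Step count and risks

Total step count: 13. Longest linear sequence: 11 steps (steps 1, 2, 3, 4, 6, 7, 9, 10, 11, 12 and 13, from 1 to 21). Steps 5 and 8 are one-step side branches.

**Step 4 (key step).** The aryloxy group is a weaker donor than an amino or alkoxy group, so cycloaddition may be slower than oligomerisation of the ynol ether or its hydration by traces of water. With a slow reaction, some cycloaddition in the meta sense could also appear. Fallback: setting out from 2, nucleophilic aromatic substitution of the phenoxide on methyl 4-fluorobenzoate (K2CO3, DMSO, 120 °C) gives 10 directly, and the route is rejoined at 10. This gives up the pyrone disconnection, bypasses steps 2 and 3 and makes no compound outside the route (entry F0).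

**Step 11.** Facial selection may be incomplete at one of the two rings, which would leave isomers with remote stereocentres that chromatography is unlikely to remove. Turnover may be slow because the peri benzyloxy group crowds and deactivates the carbonyl, and arene rings may be partly saturated at the pressure required. Fallback: setting out from 18, conjugate reduction of both pyranones with LiBH(s-Bu)3 in THF at −78 °C (1,4-hydride addition, protonation of the enolate) would give stereorandom 5-(benzyloxy)-2-[4-(benzyloxy)-3-{4-[5,7-bis(benzyloxy)-4-oxochroman-2-yl]phenoxy}phenyl]-7-methoxychroman-4-one F1, all four stereoisomers. A kinetic resolution by Noyori transfer hydrogenation follows, with RuCl(p-cymene)(TsDPEN) and HCO2H/NEt3, using the antipode of the diamine that reduces (2R)-flavanone rings faster. It converts every ring of (R) configuration into a flavan-4-ol and leaves the (2S,2''S) diketone, which is 20 and now differs in polarity from all the rest. The route is rejoined at 20 without steps 11 and 12, with at best one quarter of the material retained. The same transfer hydrogenation can also polish 20 from step 12 if a minor isomer is present.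

**Step 3.** The terminal ynol ether may be lost by hydration or self-addition during aqueous work-up and concentration, and n-BuLi may metalate the benzylic CH2 group or the arene if the temperature drifts. Fallback: setting out from 4, the same lithiation is carried out, but the acetylide 6 is quenched with i-Pr3SiOTf instead of methanol. This gives 2-[4-(benzyloxy)-3-({[tri(propan-2-yl)silyl]ethynyl}oxy)phenyl]-1,3-dioxolane F2, a silyl-capped ynol ether that can be chromatographed and stored. Treatment with n-Bu4NF in THF at −20 °C frees 7 immediately before the cycloaddition, and the route is rejoined at 7.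

**Step 6.** C-Acylation may be incomplete: the hindered, doubly charged enolate attacks the electron-rich ester slowly, and proton transfer from the product stalls the reaction. Fallback: setting out from 10, saponification (LiOH, THF/H2O) gives 4-[2-(benzyloxy)-5-(1,3-dioxolan-2-yl)phenoxy]benzoic acid F3. Steglich esterification with 12 (EDC·HCl, DMAP, CH2Cl2) gives 2-acetyl-3,5-bis(benzyloxy)phenyl 4-[2-(benzyloxy)-5-(1,3-dioxolan-2-yl)phenoxy]benzoate F4. Baker–Venkataraman acyl shift (KOH, pyridine, 50 °C) then gives 13, where the route is rejoined.

**Step 10.** Hydrogen iodide formed at 120 °C may cleave the peri benzyl ether, and the electron-rich ring A may be iodinated. Fallback: setting out from 17, base-mediated oxa-Michael ring closure (NaOAc, EtOH, reflux) gives racemic 5-(benzyloxy)-2-[4-(benzyloxy)-3-{4-[5,7-bis(benzyloxy)-4-oxo-4H-chromen-2-yl]phenoxy}phenyl]-7-methoxychroman-4-one F5. Dehydrogenation with DDQ in dioxane at reflux then gives 18, where the route is rejoined.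

## Further compounds

F0 | step 4 | none | none
F1 | step 11 | 5-(benzyloxy)-2-[4-(benzyloxy)-3-{4-[5,7-bis(benzyloxy)-4-oxochroman-2-yl]phenoxy}phenyl]-7-methoxychroman-4-one, mixture of the four stereoisomers | COc1cc(OCc2ccccc2)c2c(c1)OC(c1ccc(OCc3ccccc3)c(Oc3ccc(C4CC(=O)c5c(OCc6ccccc6)cc(OCc6ccccc6)cc5O4)cc3)c1)CC2=O
F2 | step 3 | 2-[4-(benzyloxy)-3-({[tri(propan-2-yl)silyl]ethynyl}oxy)phenyl]-1,3-dioxolane | CC(C)[Si](C#COc1cc(C2OCCO2)ccc1OCc1ccccc1)(C(C)C)C(C)C
F3 | step 6 | 4-[2-(benzyloxy)-5-(1,3-dioxolan-2-yl)phenoxy]benzoic acid | OC(=O)c1ccc(Oc2cc(C3OCCO3)ccc2OCc2ccccc2)cc1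
F4 | step 6 | 2-acetyl-3,5-bis(benzyloxy)phenyl 4-[2-(benzyloxy)-5-(1,3-dioxolan-2-yl)phenoxy]benzoate | CC(=O)c1c(OC(=O)c2ccc(Oc3cc(C4OCCO4)ccc3OCc3ccccc3)cc2)cc(OCc2ccccc2)cc1OCc1ccccc1
F5 | step 10 | racemic 5-(benzyloxy)-2-[4-(benzyloxy)-3-{4-[5,7-bis(benzyloxy)-4-oxo-4H-chromen-2-yl]phenoxy}phenyl]-7-methoxychroman-4-one | COc1cc(OCc2ccccc2)c2c(c1)OC(c1ccc(OCc3ccccc3)c(Oc3ccc(-c4cc(=O)c5c(OCc6ccccc6)cc(OCc6ccccc6)cc5o4)cc3)c1)CC2=O
A1 | alternative 1 | bis(diazoketone): each ring A carries a diazoacetyl group between a tert-butyldimethylsilyl ether and the benzylic ether to its ring B | COc1cc(O[Si](C)(C)C(C)(C)C)c(C(=O)C=[N+]=[N-])c(OCc2ccc(OCc3ccccc3)c(Oc3ccc(COc4cc(OCc5ccccc5)cc(O[Si](C)(C)C(C)(C)C)c4C(=O)C=[N+]=[N-])cc3)c2)c1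
A2 | alternative 1 | 5,5-bis-O-(tert-butyldimethylsilyl) di-O-benzyl 7-O-methyltetrahydroochnaflavone | COc1cc(O[Si](C)(C)C(C)(C)C)c2c(c1)O[C@H](c1ccc(OCc3ccccc3)c(Oc3ccc([C@@H]4CC(=O)c5c(O[Si](C)(C)C(C)(C)C)cc(OCc6ccccc6)cc5O4)cc3)c1)CC2=O
A3 | alternative 2 | (2S)-6-(diazoacetyl)-2-aryl-2,3-dihydro-4H-pyran-4-one, the aryl group being ring B of unit 1 with its benzyl ether and the complete 7-O-benzyl unit 2 | O=C(C=[N+]=[N-])C7=CC(=O)C[C@@H](c1ccc(OCc3ccccc3)c(Oc3ccc([C@@H]4CC(=O)c5c(O)cc(OCc6ccccc6)cc5O4)cc3)c1)O7
A4 | alternative 2 | methoxyacetylene | COC#C
A5 | alternative 2 | di-O-benzyl 7-O-methyltetrahydroochnaflavone | COc1cc(O)c2c(c1)O[C@H](c1ccc(OCc3ccccc3)c(Oc3ccc([C@@H]4CC(=O)c5c(O)cc(OCc6ccccc6)cc5O4)cc3)c1)CC2=O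
A6 | alternative 3 | dibromo tetraol: two 1-(2-bromoaryl)-3-arylpropane-1,3-diol chains on the benzylated diaryl ether | COc1cc(OCc2ccccc2)c([C@@H](O)C[C@H](O)c2ccc(OCc3ccccc3)c(Oc3ccc([C@@H](O)C[C@H](O)c4c(OCc5ccccc5)cc(OCc5ccccc5)cc4Br)cc3)c2)c(Br)c1
A7 | alternative 3 | tetra-O-benzyl bis(flavan-4-ol), identical with 19 | COc1cc(OCc2ccccc2)c2c(c1)O[C@H](c1ccc(OCc3ccccc3)c(Oc3ccc([C@@H]4C[C@H](O)c5c(OCc6ccccc6)cc(OCc6ccccc6)cc5O4)cc3)c1)C[C@@H]2O
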